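Ring B (C5–C10) carries oxygen on C6 and C8, separated by the bare C7 methylene. This 1,3-pattern is traced back to the enone C6(=O)–C7=C8, and C7 is treated as a carbon inserted into a five-membered ring. The route therefore builds a cis-hydrindane in which C5, C6, C8, C9 and C10 form a cyclopentane, cyclopropanates its C6=C8 silyl enol ether, and lets iron(III) cut the shared C6–C8 bond. In one operation the hydrindane becomes the decalin enone, and C5 settles into the trans ring fusion. Epoxidation and samarium diiodide then deliver the syn-6,8-diol; ene–yne metathesis writes the diene last.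

Key step: step 8

Remark on notation: atoms keep their labdane numbers (C1–C20) in every intermediate. "Syn" and "anti" refer to the methyl group on C10 (C20).

Step 1
Reactants: 1 3-methylcyclopent-2-en-1-one; 2 2-(3-chloropropyl)-2-methyl-1,3-dioxolane
Product: 4 (S)-3-methyl-3-[3-(2-methyl-1,3-dioxolan-2-yl)propyl]cyclopentan-1-one, via Grignard reagent 3 (not isolated)
Conditions: 2, Mg, THF, 50 °C; then 1, Cu(OTf)2 (3 mol %), chiral imidazolinium (NHC) salt (4 mol %), Et2O, −30 °C; aq NH4Cl
Reagents that add atoms: none
Why: Copper–NHC-catalysed asymmetric conjugate addition of a Grignard reagent to a β-methyl cyclic enone, in which the chosen ligand enantiomer selects the enone face and so sets the quaternary carbon (later C10) as S.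

Step 2
Reactants: 4 (S)-3-methyl-3-[3-(2-methyl-1,3-dioxolan-2-yl)propyl]cyclopentan-1-one
Product: 6 (S)-3a,7-dimethyl-2,3,3a,4,5,6-hexahydro-1H-inden-1-one, via diketone 5 (not isolated)
Conditions: HCl (0.2 equiv), THF/H2O, 23 °C; then KOH (0.5 equiv), MeOH, 65 °C
Reagents that add atoms: none
Why: Ketal hydrolysis followed by intramolecular aldol condensation, in which only attack of ring carbon C5 on the side-chain ketone C4 gives a six-membered ring that can dehydrate, the bridged ketols being reversible dead ends.

Step 3
Reactants: 6 (S)-3a,7-dimethyl-2,3,3a,4,5,6-hexahydro-1H-inden-1-one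
Product: 8 cis-3a,7-dimethyl-7-vinyloctahydro-1H-inden-1-one (vinyl on C4 anti and C5–H syn to C20), via silyl enol ether 7 (not isolated)
Conditions: CH2=CHMgBr, CuBr·SMe2 (20 mol %), TMSCl, HMPA, THF, −78 → −30 °C; then 1 M HCl, THF, 23 °C
Reagents that add atoms: vinylmagnesium bromide, C=C[Mg]Br
Why: TMSCl-accelerated copper-catalysed 1,4-addition to an s-cis alkylidene ketone (a pulegone-type acceptor), in which vinyl should enter C4 anti to the pseudoaxial C10 methyl group and the acid hydrolysis of 7 equilibrates C5 to the more stable cis-hydrindanone.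

Step 4
Reactants: 8 cis-3a,7-dimethyl-7-vinyloctahydro-1H-inden-1-one
Product: 10 cis-2,3a,7-trimethyl-7-vinyloctahydro-1H-inden-1-one (C8 epimers), via lithium enolate 9 (not isolated)
Conditions: LDA, THF, −78 °C; MeI, −78 → 0 °C
Reagents that add atoms: iodomethane, CI
Why: Kinetic enolate alkylation, in which LDA deprotonates the open C8 methylene rather than the C5 methine wedged between two quaternary carbons, and the C8 configuration does not matter because C8 becomes sp2 in step 5.

Step 5
Reactants: 10 cis-2,3a,7-trimethyl-7-vinyloctahydro-1H-inden-1-one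
Product: 11 cis-2,3a,7-trimethyl-7-vinyl-3a,4,5,6,7,7a-hexahydro-1H-inden-1-one
Conditions: IBX, DMSO/fluorobenzene, 70 °C
Reagents that add atoms: none
Why: IBX dehydrogenation of a ketone, regiochemically unambiguous because C8–C9 is the only α,β pair with hydrogen on both carbons (C4 and C10 are quaternary), with the epimerisable C5 staying in the less strained cis-fused form.

Step 6
Reactants: 11 cis-2,3a,7-trimethyl-7-vinyl-3a,4,5,6,7,7a-hexahydro-1H-inden-1-one; 12 (4-bromobut-1-yn-1-yl)trimethylsilane
Product: 14 C6=C8 trimethylsilyl enol ether of the cis-hydrindanone bearing the 4-(trimethylsilyl)but-3-yn-1-yl chain on C9 (chain syn to C20), via Grignard reagent 13 (not isolated)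
Conditions: 12, Mg, THF; then 11, CuBr·SMe2 (20 mol %), TMSCl, HMPA, THF, −78 → −40 °C; Et3N, aq NaHCO3
Reagents that add atoms: chlorotrimethylsilane, C[Si](C)(C)Cl
Why: Copper-catalysed conjugate addition with in situ silylation, in which the quaternary C4 favours the cis-hydrindenone conformer with the C10–C1 bond pseudoaxial on the concave face, so the nucleophile should enter C9 from the convex face, syn to C20, and TMSCl fixes the enolate regiospecifically as the C6=C8 enol ether.

Step 7
Reactants: 14 C6=C8 trimethylsilyl enol ether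
Product: 15 siloxycyclopropane (14 with the methylene C7 added across C6=C8; either face)
Conditions: Et2Zn, CH2I2, CH2Cl2, 0 → 23 °C
Reagents that add atoms: diiodomethane, ICI
Why: Furukawa-type Simmons–Smith cyclopropanation, in which the electron-rich silyl enol ether reacts well ahead of the neopentyl vinyl group and the silyl alkyne, and the face of attack is irrelevant because C6 and C8 become sp2 again in step 8.

Step 8
Reactants: 15 siloxycyclopropane
Product: 17 trans-fused 4-(but-3-yn-1-yl)-3,4a,8-trimethyl-8-vinyl-4a,5,6,7,8,8a-hexahydronaphthalen-1(4H)-one (C6 ketone and C7=C8; C5–H anti to C20), via β-chloro ketone 16 (not isolated)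
Conditions: FeCl3 (2.5 equiv, concentrated), DMF, 0 → 23 °C; then NaOMe, MeOH, 23 → 50 °C
Reagents that add atoms: none
Why: Fe(III) oxidises the siloxycyclopropane by one electron and removes the silyl group as TMSCl; the resulting cyclopropyloxy radical undergoes β-scission of the internal C6–C8 bond shared by cyclopentane and cyclopropane, so that C7 becomes a ring member, C6 the ketone and C8 a tertiary radical that abstracts chlorine from a second FeCl3 to give 16. The closest known reaction type is the FeCl3-mediated oxidative ring expansion of 1-siloxybicyclo[n.1.0]alkanes to β-chloro ketones and, after base, to the homologous 2-cycloalkenones. No ring is closed by bond formation: ring B (C5–C6–C7–C8–C9–C10) arises from the five-membered ring C5–C6–C8–C9–C10 by cleavage of the zero bridge of the bicyclo[3.1.0]hexane. Methoxide then removes HCl by E1cB, frees the alkyne and equilibrates C5 through the enolate to the trans-decalin, which is favoured because the cis isomer must place either the quaternary C4 or the C9 chain axial on ring B; C4, C9 and C10 are not touched, and C9, now the γ-position of the enone, already holds its chain equatorial. The step needs internal rather than external cyclopropane cleavage, which the C8 methyl group (tertiary versus primary radical) and strain release secure. It also needs chlorine transfer to outrun 5-exo addition of the C8 radical to the silyl alkyne, which an excess of concentrated FeCl3 should secure.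

Step 9
Reactants: 17 trans-fused enone
Product: 18 7,8-epoxy-6-ketone (epoxide oxygen anti to C20)
Conditions: 30 % H2O2, NaOH (0.3 equiv), MeOH, 0 → 23 °C
Reagents that add atoms: hydrogen peroxide, OO
Why: Weitz–Scheffer nucleophilic epoxidation, in which hydroperoxide should attack C8 from the face anti to the axial C10 methyl group (the other face is blocked 1,3-diaxially) and so sets C8 and C7, while vinyl and alkyne are inert to the nucleophilic oxidant.

Step 10
Reactants: 18 7,8-epoxy-6-ketone
Product: 20 6,8-diol (both hydroxyl groups equatorial and anti to C20), via aldol 19 (not isolated)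
Conditions: SmI2 (2.5 equiv), THF/MeOH, −78 °C; then SmI2 (4 equiv), H2O, Et3N, 0 → 23 °C
Reagents that add atoms: none
Why: Single-electron reduction, in which SmI2 first cleaves the C7–O bond of the α,β-epoxy ketone to give 19 with C8 untouched, and the SmI2–water–amine system then reduces the hindered C6 ketone through ketyl and carbanion protonation to the thermodynamically favoured equatorial alcohol, since an axial C6–O would be 1,3-diaxial to the methyl groups on C4 and C10.

Step 11
Reactants: 20 6,8-diol
Product: 21 6-acetate of 20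
Conditions: Ac2O, pyridine, DMAP (10 mol %), CH2Cl2, 23 °C
Reagents that add atoms: acetic anhydride, CC(=O)OC(C)=O
Why: Chemoselective DMAP-catalysed acylation, in which the secondary equatorial C6 hydroxyl reacts and the tertiary C8 hydroxyl does not at room temperature.

Step 12
Reactants: 21 6-acetate
Product: 23 6-acetoxy-8-hydroxy-18-alcohol with the but-3-yn-1-yl chain on C9, via aldehyde 22 (not isolated)
Conditions: O3, CH2Cl2/MeOH, −78 °C (Sudan Red end point); Me2S; then NaBH4, −40 → 0 °C; AcOH quench
Reagents that add atoms: ozone, [O-][O+]=O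
Why: Ozonolysis with reductive work-up, in which the vinyl group is consumed well before the terminal alkyne, cold borohydride reduces only the neopentyl aldehyde, the acidic quench guards against O6→O18 acetyl migration, and C4 keeps its configuration.

Step 13
Reactants: 23 alkyne
Product: 24 ent-6α-acetoxylabda-13(16),14-diene-8α,18-diol (target, CNP0312185.1)
Conditions: ethylene (1 atm), Grubbs second-generation catalyst (5 mol %), CH2Cl2, 40 °C
Reagents that add atoms: ethylene, C=C
Why: Ene–yne cross metathesis with ethylene turns the terminal alkyne into the 2-substituted buta-1,3-diene (C13=C16 and C14=C15), tolerates free hydroxyl groups and the acetate, and touches no stereocentre.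

Compound list
1 | 3-methylcyclopent-2-en-1-one | CC1=CC(=O)CC1 | starting material
2 | 2-(3-chloropropyl)-2-methyl-1,3-dioxolane | CC1(CCCCl)OCCO1 | starting material
3 | [3-(2-methyl-1,3-dioxolan-2-yl)propyl]magnesium chloride | CC1(CCC[Mg]Cl)OCCO1 | intermediate
4 | (S)-3-methyl-3-[3-(2-methyl-1,3-dioxolan-2-yl)propyl]cyclopentan-1-one | O=C1C[C@@](C)(CCCC2(C)OCCO2)CC1 | intermediate
5 | (S)-3-methyl-3-(4-oxopentyl)cyclopentan-1-one | O=C1C[C@@](C)(CCCC(C)=O)CC1 | intermediate
6 | (S)-3a,7-dimethyl-2,3,3a,4,5,6-hexahydro-1H-inden-1-one | CC1=C2C(=O)CC[C@]2(C)CCC1 | intermediate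
7 | C5=C6 trimethylsilyl enol ether of 8 (vinyl on C4 anti to C20) | C1C[C@]2(C)CCC[C@](C)(C=C)C2=C1O[Si](C)(C)C | intermediate
8 | cis-3a,7-dimethyl-7-vinyloctahydro-1H-inden-1-one (vinyl anti, C5–H syn to C20) | C1C[C@]2(C)CCC[C@](C)(C=C)[C@@H]2C1=O | intermediate
9 | lithium C6=C8 enolate of 8 | C=1C[C@]2(C)CCC[C@](C)(C=C)[C@@H]2C=1O[Li] | intermediate
10 | cis-2,3a,7-trimethyl-7-vinyloctahydro-1H-inden-1-one (epimers at C8) | CC1C[C@]2(C)CCC[C@](C)(C=C)[C@@H]2C1=O | intermediate
11 | cis-2,3a,7-trimethyl-7-vinyl-3a,4,5,6,7,7a-hexahydro-1H-inden-1-one | CC1=C[C@]2(C)CCC[C@](C)(C=C)[C@@H]2C1=O | intermediate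
12 | (4-bromobut-1-yn-1-yl)trimethylsilane | C[Si](C)(C)C#CCCBr | starting material
13 | [4-(trimethylsilyl)but-3-yn-1-yl]magnesium bromide | C[Si](C)(C)C#CCC[Mg]Br | intermediate
14 | trimethyl{[cis-2,3a,7-trimethyl-3-[4-(trimethylsilyl)but-3-yn-1-yl]-7-vinyl-3a,4,5,6,7,7a-hexahydro-3H-inden-1-yl]oxy}silane (chain on C9 syn to C20) | C[Si](C)(C)C#CCC[C@H]1[C@]2(C)CCC[C@](C)(C=C)[C@@H]2C(O[Si](C)(C)C)=C1C | intermediate
15 | siloxycyclopropane: 14 with CH2 (C7) bridging C6 and C8 (mixture at C6/C8, erased in step 8) | C[Si](C)(C)C#CCC[C@H]1[C@]2(C)CCC[C@](C)(C=C)[C@@H]2C3(O[Si](C)(C)C)CC13C | intermediate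
16 | cis-fused 3-chloro-3,4a,8-trimethyl-4-[4-(trimethylsilyl)but-3-yn-1-yl]-8-vinyloctahydronaphthalen-1(2H)-one (C8 epimers) | C[Si](C)(C)C#CCC[C@H]1[C@]2(C)CCC[C@](C)(C=C)[C@@H]2C(=O)CC1(C)Cl | intermediate
17 | trans-fused 4-(but-3-yn-1-yl)-3,4a,8-trimethyl-8-vinyl-4a,5,6,7,8,8a-hexahydronaphthalen-1(4H)-one | C#CCC[C@H]1[C@]2(C)CCC[C@](C)(C=C)[C@H]2C(=O)C=C1C | intermediate
18 | 7,8-epoxide of 17, oxygen anti to C20 | C#CCC[C@H]1[C@]2(C)CCC[C@](C)(C=C)[C@H]2C(=O)[C@@H]3O[C@]13C | intermediate
19 | 8-hydroxy-6-ketone (aldol), C8–OH anti to C20 | C#CCC[C@H]1[C@]2(C)CCC[C@](C)(C=C)[C@H]2C(=O)C[C@]1(C)O | intermediate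
20 | 6,8-diol, both hydroxyl groups equatorial and anti to C20 | C#CCC[C@H]1[C@]2(C)CCC[C@](C)(C=C)[C@H]2[C@H](O)C[C@]1(C)O | intermediate
21 | 6-acetate of 20 | C#CCC[C@H]1[C@]2(C)CCC[C@](C)(C=C)[C@H]2[C@H](OC(C)=O)C[C@]1(C)O | intermediate
22 | C18 aldehyde (formyl on C4 in place of vinyl) | C#CCC[C@H]1[C@]2(C)CCC[C@](C)(C=O)[C@H]2[C@H](OC(C)=O)C[C@]1(C)O | intermediate
23 | C18 alcohol with but-3-yn-1-yl chain on C9 | C#CCC[C@H]1[C@]2(C)CCC[C@](C)(CO)[C@H]2[C@H](OC(C)=O)C[C@]1(C)O | intermediate
24 | ent-6α-acetoxylabda-13(16),14-diene-8α,18-diol | C=CC(=C)CC[C@H]1[C@]2(C)CCC[C@](C)(CO)[C@H]2[C@H](OC(C)=O)C[C@]1(C)O | target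

Total steps: 13. Longest linear sequence: 13 (1 → 24).

Steps most likely to fail

Step 8. The tertiary C8 radical may add to the silyl alkyne, or be over-oxidised, before chlorine transfer. Lewis-acid protodesilylation may also open the external cyclopropane bond. The fallback sets out from 14 and comes back at 17, and it replaces the radical process by a polar, two-electron ring expansion. Dibromocarbene (CHBr3, KOtBu, pentane, −20 °C) adds to the enol ether of 14 to give the 7,7-dibromo siloxycyclopropane F1. On warming in toluene, the cyclopropyl-to-allyl cation electrocyclic opening expels bromide and the silyl group and gives the ring-enlarged cis-fused 7-bromo enone F2. Zinc in acetic acid removes the α-bromine to give the cis-fused silyl-alkyne enone F3. The NaOMe/MeOH treatment of step 8 then converts F3 into 17.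

Step 10. Facial control may be poor when the C6 ketyl is protonated, and ring B may open by retro-aldol reaction at the aldol stage. The fallback sets out from 18 and comes back at 21, and it replaces thermodynamic electron-transfer control by hydride delivery plus SN2 inversion. Compound 18 is treated with only two equivalents of SmI2 (THF/MeOH, −78 °C) and 19 is isolated. NaBH4/CeCl3 delivers hydride from the open face anti to C20 and gives the axial C6 alcohol, the 6-epi-diol F4. A Mitsunobu reaction with acetic acid (PPh3, DIAD, toluene) installs the acetate with inversion and gives 21 directly.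

Step 1. Enantioselectivity may be lost, and 1,2-addition may compete, when a THF-borne functionalised Grignard reagent meets the five-membered enone. The fallback sets out from 3 and comes back at 4, and it exchanges the roles of nucleophile and β-substituent. Grignard reagent 3 adds 1,2 to commercial 3-ethoxycyclopent-2-en-1-one. Mild acid hydrolysis (Stork–Danheiser transposition) gives 3-[3-(2-methyl-1,3-dioxolan-2-yl)propyl]cyclopent-2-en-1-one F5. An NHC–copper-catalysed asymmetric conjugate addition of Me3Al (THF, −78 °C), a reaction class established for β-alkyl cyclopentenones, then brings in the methyl group and gives 4.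

Further compounds
F1 | step 8 | 7,7-dibromo siloxycyclopropane (14 with CBr2 bridging C6 and C8) | C[Si](C)(C)C#CCC[C@H]1[C@]2(C)CCC[C@](C)(C=C)[C@@H]2C3(O[Si](C)(C)C)C(Br)(Br)C13C
F2 | step 8 | cis-fused 7-bromo enone (2-bromo-3,4a,8-trimethyl-4-[4-(trimethylsilyl)but-3-yn-1-yl]-8-vinyl-4a,5,6,7,8,8a-hexahydronaphthalen-1(4H)-one) | C[Si](C)(C)C#CCC[C@H]1[C@]2(C)CCC[C@](C)(C=C)[C@@H]2C(=O)C(Br)=C1C
F3 | step 8 | cis-fused silyl-alkyne enone (5-epimer of 17 carrying the alkynyl trimethylsilyl group) | C[Si](C)(C)C#CCC[C@H]1[C@]2(C)CCC[C@](C)(C=C)[C@@H]2C(=O)C=C1C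
F4 | step 10 | 6-epi-diol (axial C6–OH, syn to C20) | C#CCC[C@H]1[C@]2(C)CCC[C@](C)(C=C)[C@H]2[C@@H](O)C[C@]1(C)O
F5 | step 1 | 3-[3-(2-methyl-1,3-dioxolan-2-yl)propyl]cyclopent-2-en-1-one | O=C1C=C(CCCC2(C)OCCO2)CC1
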